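All constants stand for no real mixture; no experiment stands behind them.

The catalyst is single-handed: at 80 °C it couples partner to left-handed substrate with a selectivity factor of 51.4 over right-handed substrate. The flasks differ in their temperature.

the same everywhere: left-handed substrate 0.050 M; gas 16 mM (held); catalyst 0.1 mol%; right-handed substrate 0.050 M; time 30 h

|  | temperature | remark |
|---|---|---|
| north-west | 110 °C |  |
| south |  | at 50 °C until 20 h, from then on at 110 °C |
| south-east | 50 °C |  |
| west | 80 °C |  |

    partner + catalyst + left-handed substrate → catalyst + left-handed product (k1 = 11.2 M⁻² s⁻¹, Ea1 = 56.0 kJ mol⁻¹)
    partner + catalyst + right-handed substrate → catalyst + right-handed product (k2 = 0.218 M⁻² s⁻¹, Ea2 = 47.0 kJ mol⁻¹)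
    left-handed substrate ⇌ right-handed substrate (k3 = 2.05 × 10⁻⁵ s⁻¹, Ea3 = 129 kJ mol⁻¹)
    2 partner → self-condensation product (k4 = 8.16 × 10⁻⁴ M⁻¹ s⁻¹, Ea4 = 75.0 kJ mol⁻¹)
    gas ⇌ partner, rate k5*(csat - [partner]) (k5 = 9.10 × 10⁻⁵ s⁻¹, csat = 16 mM)
    (constants at 80 °C)

- catalyst is single-handed; left-handed substrate and right-handed substrate are mirror images of each other, charged as a racemate, each of them at the stated concentration
- a doubled species enters its step squared and goes two at a time
- at the start none of partner is dissolved
- constants are those at 80 °C; use the activation energies for any other temperature

1. the flask that comes out highest in amount of left-handed product, in percent of the left-handed substrate and right-handed substrate together charged, or "all alike" when all lie within 1.5 percentage points (north-west / south / south-east / west / all alike)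
2. left-handed product at the end, in percent of the left-handed substrate and right-handed substrate together charged, north-west
3. left-handed product at the end, in percent of the left-handed substrate and right-handed substrate together charged, south
4. left-handed product at the end, in percent of the left-handed substrate and right-handed substrate together charged, south-east
5. left-handed product at the end, in percent of the left-handed substrate and right-handed substrate together charged, west

The catalyst stands at 5.00 × 10⁻⁵ M, reckoned on left-handed substrate as charged. For [partner] I set the gas feed equal to the loss by self-condensation plus the loss by coupling, with each substrate form taken at 0.7 of its charge as a mid-run guess. The coupling constant κ, pseudo-first-order in left-handed substrate, is k[catalyst][partner] with the step's constant at the flask's temperature. Racemisation is counted both ways.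

| Flask | [partner] | κ | racemisation |
|---|---|---|---|
| north-west | 5.85 mM | 0.0525 h⁻¹ | 4.60 h⁻¹ |
| west | 11.3 mM | 0.0228 h⁻¹ | 0.148 h⁻¹ |
| south-east | 15.1 mM | 0.00517 h⁻¹ | 0.00250 h⁻¹ |

In the north-west row, racemisation is 87.6 times κ, so the two forms stay level and act as one pool, of which the reactive form is half. The pool therefore falls with the drain constant D, which is κ divided by two: 0.0263 h⁻¹. The fraction left in north-west is exp(−Dt), or 45.5%, which makes 54.5% left-handed product.

In the west row, racemisation is 6.49 times κ. The same rule gives 28.9%.

In the south-east row, racemisation is slower than κ, so left-handed substrate drains by itself. Its half of the charge yields 7.18%.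

South spends 20 h on the south-east κ, which leaves 95.1% of the pool. It then spends 10.0 h on the north-west D, which keeps a fraction 76.9% and makes 26.9%. My pick is north-west.

The forecast, which reckoned the catalyst as a share “of total substrate” where I reckon it on left-handed substrate, named north-west, with 71% for north-west, 42% for south, 13% for south-east and 40% for west.

The simulation gives north-west as highest, with 52.6% for north-west, 27.3% for south, 6.49% for south-east and 25.3% for west.

In south at 30.0 h, left-handed substrate has a forward half-life into right-handed substrate of 0.30 h, shorter than its 13 h by coupling. The two forms stand there at 35.9% and 36.3%. The north-west pool holds 46.5% at 30.0 h, against the 45.5% reckoned from D. Applied to south from the 95.7% standing at 20.0 h, D gives 73.6% at the end, and the south flask holds 72.2%.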